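**Strategy.** The route rests on cutting the quinone ring of the naphthazarin core at C3–C4 and C1–C2. The carbonyl carbons C1 and C4 sit on the ring-fusion carbons C8a and C4a, and C2=C3 (C2 bearing the side chain, C3 only hydrogen) is an alkyne in disguise. In one operation a lithium acetylide adds to a symmetric benzocyclobutenedione and the adduct, on heating, ring-expands to the 1,4-naphthoquinone at its final oxidation level. The precursors are 3,6-dimethoxybenzocyclobutene-1,2-dione and an (R)-propargylic silyl ether that already holds the only stereocentre. A tert-butyldiphenylsilyl group is used so that the ether survives the nitric acid of the later demethylation. The ester is attached last.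

Key step: step 9

Assumption: the naphthazarin core is handled as the drawn 5,8-dihydroxy-1,4-quinone tautomer (the tautomers equilibrate), and 3,4-dimethylpent-3-enoic acid is taken as a purchasable acid.

**Step 1**
Reactants: 1 2-bromo-1,4-dimethoxybenzene; 2 1,1-dimethoxyethene
Product: 5 3,6-dimethoxybenzocyclobuten-1(2H)-one, via 3,6-dimethoxybenzyne 3 (not isolated), via dimethyl ketal 4 (not isolated)
Conditions: NaNH2, THF, reflux; then 1 M HCl, THF–H2O, rt
Reagents that add atoms: water, O
Why: Amide-induced dehydrobromination should give the symmetric aryne, which undergoes [2+2] cycloaddition with the electron-rich ketene acetal, and dilute acid then hydrolyses the strained ketal (aryne–ketene acetal cycloaddition, ketal hydrolysis).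

**Step 2**
Reactants: 5 3,6-dimethoxybenzocyclobuten-1(2H)-one
Product: 6 2,2-dibromo-3,6-dimethoxybenzocyclobuten-1(2H)-one
Conditions: NBS (2.2 equiv), (PhCO2)2 (cat.), PhCF3, reflux
Reagents that add atoms: N-bromosuccinimide, O=C1CCC(=O)N1Br
Why: Wohl–Ziegler radical bromination should occur twice at the only benzylic methylene, which is also alpha to the ketone, while the non-polar medium disfavours ionic bromination of the dimethoxyarene.

**Step 3**
Reactants: 6 2,2-dibromo-3,6-dimethoxybenzocyclobuten-1(2H)-one
Product: 7 3,6-dimethoxybenzocyclobutene-1,2-dione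
Conditions: AgOCOCF3 (2.2 equiv), MeCN–H2O, rt to 50 °C
Reagents that add atoms: water, O
Why: Silver-assisted hydrolysis of the geminal dibromide should unmask the second carbonyl without the hot mineral acid that would endanger the aryl ethers (gem-dihalide hydrolysis).

**Step 4**
Reactants: 8 4-methylpent-3-enoic acid
Product: 9 N-methoxy-N,4-dimethylpent-3-enamide
Conditions: MeNH(OMe)·HCl, EDC·HCl, N-methylmorpholine, CH2Cl2, 0 °C to rt
Reagents that add atoms: N,O-dimethylhydroxylamine hydrochloride, CNOC.Cl
Why: Carbodiimide amidation gives the Weinreb amide under conditions mild enough to leave the beta,gamma-alkene where it is.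

**Step 5**
Reactants: 9 N-methoxy-N,4-dimethylpent-3-enamide; 10 trimethylsilylacetylene
Product: 12 6-methyl-1-(trimethylsilyl)hept-5-en-1-yn-3-one, via lithium (trimethylsilyl)acetylide 11 (not isolated)
Conditions: 10, n-BuLi, THF, −78 °C; then 9, −78 to −20 °C; cold aq. NH4Cl
Reagents that add atoms: none
Why: The acetylide should add only once because the chelated tetrahedral adduct persists until the cold buffered quench, which also keeps the skipped enone from moving into conjugation (Weinreb ketone synthesis).

**Step 6**
Reactants: 12 6-methyl-1-(trimethylsilyl)hept-5-en-1-yn-3-one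
Product: 13 (3R)-6-methyl-1-(trimethylsilyl)hept-5-en-1-yn-3-ol
Conditions: RuCl[(R,R)-TsDPEN](p-cymene) (1 mol%), i-PrOH, rt
Reagents that add atoms: none
Why: Noyori asymmetric transfer hydrogenation of the alkynyl ketone with the (R,R)-configured catalyst should deliver hydride to the face that gives the (R)-propargylic alcohol, the alkyne acting as the directing π-substituent; this sets the only stereocentre of the target.

**Step 7**
Reactants: 13 (3R)-6-methyl-1-(trimethylsilyl)hept-5-en-1-yn-3-ol
Product: 14 tert-butyl{[(3R)-6-methyl-1-(trimethylsilyl)hept-5-en-1-yn-3-yl]oxy}diphenylsilane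
Conditions: TBDPSCl, imidazole, DMF, rt
Reagents that add atoms: tert-butyl(chloro)diphenylsilane, CC(C)(C)[Si](Cl)(c1ccccc1)c1ccccc1
Why: Silylation of a secondary alcohol is routine, and the tert-butyldiphenylsilyl ether is chosen for its resistance to aqueous acid; the C–O bond at the stereocentre is not touched.

**Step 8**
Reactants: 14 tert-butyl{[(3R)-6-methyl-1-(trimethylsilyl)hept-5-en-1-yn-3-yl]oxy}diphenylsilane
Product: 15 tert-butyl{[(3R)-6-methylhept-5-en-1-yn-3-yl]oxy}diphenylsilane
Conditions: K2CO3, MeOH, rt
Reagents that add atoms: none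
Why: Carbonate-mediated methanolysis cleaves the alkynyl C–Si bond selectively because the hindered silyl ether on oxygen is inert to these conditions (protiodesilylation).

**Step 9**
Reactants: 7 3,6-dimethoxybenzocyclobutene-1,2-dione; 15 tert-butyl{[(3R)-6-methylhept-5-en-1-yn-3-yl]oxy}diphenylsilane
Product: 20 2-[(1R)-1-(tert-butyldiphenylsilyloxy)-4-methylpent-3-en-1-yl]-5,8-dimethoxy-1,4-naphthoquinone, via lithium acetylide 16 (not isolated), via alkynyl carbinol 17 (not isolated), via enynyl ketene 18 (not isolated), via diradical 19 (not isolated)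
Conditions: 15, n-BuLi, THF, −78 °C; add to 7, THF, −78 °C; aq. NH4Cl, −78 °C; crude carbinol, degassed p-xylene, 138 °C
Reagents that add atoms: none
Why: Acetylide 16 adds once to one of the two equivalent carbonyls of 7 (C3–C4) and the cold quench gives carbinol 17; on heating, 4π-electrocyclic opening of the four-membered ring, with the hydroxyl turning outward and the alkynyl group inward, gives the ortho-quinoid enynyl ketene 18. The central ketene carbon then bonds to the distal alkyne carbon (C1–C2) in a 6-endo-dig cycloaromatisation that closes the quinone ring as the aryl/aryloxyl diradical 19, and shift of the hydroxyl hydrogen to the C3 radical gives quinone 20 at its final oxidation level. The closest known reaction is the Moore rearrangement of 4-alkynyl-4-hydroxycyclobutenones to quinones, which extends to benzo-fused cases that give 1,4-naphthoquinones. No stereocentre is formed, and the (R)-carbinol carbon lies outside the reacting array, so its configuration is carried through unchanged. The step needs mono-addition (inverse addition at −78 °C and a cold quench), needs no regiocontrol (7 is symmetric), and needs six-membered closure to win over 5-exo-dig closure to an alkylidene indanedione and over capture of the C3 radical by the side-chain alkene, which the sp3, non-radical-stabilising substituent on the distal alkyne carbon and the free tertiary hydroxyl as an internal hydrogen donor should secure.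

**Step 10**
Reactants: 20 2-[(1R)-1-(tert-butyldiphenylsilyloxy)-4-methylpent-3-en-1-yl]-5,8-dimethoxy-1,4-naphthoquinone
Product: 22 2-[(1R)-1-(tert-butyldiphenylsilyloxy)-4-methylpent-3-en-1-yl]-5,8-dihydroxy-1,4-naphthoquinone, via naphthalene-1,4,5,8-tetraone 21 (not isolated)
Conditions: AgO, 6 M HNO3, 1,4-dioxane, rt, 10 min; then aq. Na2S2O4, EtOAc, rt
Reagents that add atoms: water, O
Why: Oxidative demethylation with AgO in nitric acid should turn the dimethoxyarene ring into a second quinone and dithionite then reduces tetraone 21 by two electrons to the naphthazarin, the acid-stable silyl ether shielding the carbinol as an acyl group does in related 5,8-dimethoxy-1,4-naphthoquinones.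

**Step 11**
Reactants: 22 2-[(1R)-1-(tert-butyldiphenylsilyloxy)-4-methylpent-3-en-1-yl]-5,8-dihydroxy-1,4-naphthoquinone
Product: 23 5,8-dihydroxy-2-[(1R)-1-hydroxy-4-methylpent-3-en-1-yl]-1,4-naphthoquinone
Conditions: TBAF, AcOH, THF, 0 °C to rt
Reagents that add atoms: none
Why: Fluoride cleaves the Si–O bond while the acetic acid buffer keeps the acidic peri-hydroxyquinone from being deprotonated, and no bond at the stereocentre is broken (fluoride desilylation).

**Step 12**
Reactants: 23 5,8-dihydroxy-2-[(1R)-1-hydroxy-4-methylpent-3-en-1-yl]-1,4-naphthoquinone; 24 3,4-dimethylpent-3-enoic acid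
Product: 25 (1R)-1-(5,8-dihydroxy-1,4-dioxo-1,4-dihydronaphthalen-2-yl)-4-methylpent-3-en-1-yl 3,4-dimethylpent-3-enoate
Conditions: DCC, DMAP (cat.), CH2Cl2, 0 °C
Reagents that add atoms: none
Why: Steglich esterification should acylate only the aliphatic hydroxyl because both phenols are tied up in hydrogen bonds to the quinone carbonyls, the low temperature and small amount of DMAP limit migration of the beta,gamma-alkene of the acid, and the configuration is retained since the carbinol C–O bond stays intact.

**Compound list**
1 | 2-bromo-1,4-dimethoxybenzene | COc1ccc(OC)c(Br)c1 | starting material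
2 | 1,1-dimethoxyethene | C=C(OC)OC | starting material
3 | 3,6-dimethoxybenzyne (1,4-dimethoxy-2,3-didehydrobenzene) | COC1=CC=C(OC)C#C1 | intermediate
4 | 2,5,7,7-tetramethoxybicyclo[4.2.0]octa-1,3,5-triene (dimethyl ketal of 5) | COc1ccc(OC)c2c1CC2(OC)OC | intermediate
5 | 3,6-dimethoxybenzocyclobuten-1(2H)-one | COc1ccc(OC)c2c1CC2=O | intermediate
6 | 2,2-dibromo-3,6-dimethoxybenzocyclobuten-1(2H)-one | COc1ccc(OC)c2c1C(Br)(Br)C2=O | intermediate
7 | 3,6-dimethoxybenzocyclobutene-1,2-dione | COc1ccc(OC)c2c1C(=O)C2=O | intermediate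
8 | 4-methylpent-3-enoic acid | CC(C)=CCC(=O)O | starting material
9 | N-methoxy-N,4-dimethylpent-3-enamide | CC(C)=CCC(=O)N(C)OC | intermediate
10 | trimethylsilylacetylene | C#C[Si](C)(C)C | starting material
11 | lithium (trimethylsilyl)acetylide | [Li]C#C[Si](C)(C)C | intermediate
12 | 6-methyl-1-(trimethylsilyl)hept-5-en-1-yn-3-one | CC(C)=CCC(=O)C#C[Si](C)(C)C | intermediate
13 | (3R)-6-methyl-1-(trimethylsilyl)hept-5-en-1-yn-3-ol | CC(C)=CC[C@@H](O)C#C[Si](C)(C)C | intermediate
14 | tert-butyl{[(3R)-6-methyl-1-(trimethylsilyl)hept-5-en-1-yn-3-yl]oxy}diphenylsilane | CC(C)=CC[C@@H](O[Si](c1ccccc1)(c1ccccc1)C(C)(C)C)C#C[Si](C)(C)C | intermediate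
15 | tert-butyl{[(3R)-6-methylhept-5-en-1-yn-3-yl]oxy}diphenylsilane | CC(C)=CC[C@@H](O[Si](c1ccccc1)(c1ccccc1)C(C)(C)C)C#C | intermediate
16 | lithium acetylide of 15, lithium on the terminal alkyne carbon, (3R) | CC(C)=CC[C@@H](O[Si](c1ccccc1)(c1ccccc1)C(C)(C)C)C#C[Li] | intermediate
17 | 2-{(3R)-3-[(tert-butyldiphenylsilyl)oxy]-6-methylhept-5-en-1-yn-1-yl}-2-hydroxy-3,6-dimethoxybenzocyclobuten-1(2H)-one, both epimers at the ring carbinol carbon | CC(C)=CC[C@@H](O[Si](c1ccccc1)(c1ccccc1)C(C)(C)C)C#CC1(O)C(=O)c2c(OC)ccc(OC)c21 | intermediate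
18 | ring-opened ortho-quinoid ketene: 2,5-dimethoxycyclohexa-2,4-diene with an exocyclic C=C=O on C1 and an exocyclic C(OH)–C≡C–CH(OTBDPS)CH2CH=CMe2 on C6, alkynyl group syn to the ketene, (R) at the silyloxy carbon | CC(C)=CC[C@@H](O[Si](c1ccccc1)(c1ccccc1)C(C)(C)C)C#C/C(O)=C1/C(OC)=CC=C(OC)C1=C=O | intermediate
19 | diradical: 2-[(1R)-1-(tert-butyldiphenylsilyloxy)-4-methylpent-3-en-1-yl]-4-hydroxy-5,8-dimethoxynaphthalene with an oxyl radical on the C1 oxygen and a σ-radical at C3 | CC(C)=CC[C@@H](O[Si](c1ccccc1)(c1ccccc1)C(C)(C)C)c1[c]c(O)c2c(OC)ccc(OC)c2c1[O] | intermediate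
20 | 2-[(1R)-1-(tert-butyldiphenylsilyloxy)-4-methylpent-3-en-1-yl]-5,8-dimethoxy-1,4-naphthoquinone | CC(C)=CC[C@@H](O[Si](c1ccccc1)(c1ccccc1)C(C)(C)C)C1=CC(=O)c2c(OC)ccc(OC)c2C1=O | intermediate
21 | 2-[(1R)-1-(tert-butyldiphenylsilyloxy)-4-methylpent-3-en-1-yl]naphthalene-1,4,5,8-tetraone | CC(C)=CC[C@@H](O[Si](c1ccccc1)(c1ccccc1)C(C)(C)C)C1=CC(=O)C2=C(C1=O)C(=O)C=CC2=O | intermediate
22 | 2-[(1R)-1-(tert-butyldiphenylsilyloxy)-4-methylpent-3-en-1-yl]-5,8-dihydroxy-1,4-naphthoquinone | CC(C)=CC[C@@H](O[Si](c1ccccc1)(c1ccccc1)C(C)(C)C)C1=CC(=O)c2c(O)ccc(O)c2C1=O | intermediate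
23 | 5,8-dihydroxy-2-[(1R)-1-hydroxy-4-methylpent-3-en-1-yl]-1,4-naphthoquinone | CC(C)=CC[C@@H](O)C1=CC(=O)c2c(O)ccc(O)c2C1=O | intermediate
24 | 3,4-dimethylpent-3-enoic acid | CC(C)=C(C)CC(=O)O | starting material
25 | (1R)-1-(5,8-dihydroxy-1,4-dioxo-1,4-dihydronaphthalen-2-yl)-4-methylpent-3-en-1-yl 3,4-dimethylpent-3-enoate | CC(C)=CC[C@@H](OC(=O)CC(C)=C(C)C)C1=CC(=O)c2c(O)ccc(O)c2C1=O | target

**Total step count:** 12 steps.
**Longest linear sequence:** 9 steps (steps 4 to 12); the dione branch (steps 1 to 3) joins at step 9.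

**Steps most likely to fail**

1. Step 9. The diradical may close through the proximal alkyne carbon to the five-membered alkylidene indanedione, or its C3 radical may be intercepted by the side-chain alkene before hydrogen transfer, so that little quinone forms. The fallback sets out from dione 7 and alkyne 15 and builds the same ring by metal insertion instead of thermal ring opening. ClCo(PPh3)3 (monovalent cobalt) in benzene should insert into the C1–C2 bond of 7 to give chlorobis(triphenylphosphine)(3,6-dimethoxyphthaloyl)cobalt F1. Exchange of the phosphines with dimethylglyoxime in pyridine gives chloro(dimethylglyoxime)(pyridine)(3,6-dimethoxyphthaloyl)cobalt F2. Heating F2 with 15 and CoCl2·6H2O in MeCN at 80 °C should insert the alkyne and release quinone 20 by reductive elimination, where the route resumes. The symmetric phthaloyl unit again removes any regiochemical question, and no radical is involved.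

2. Step 10. The silyl ether may be lost in the nitric acid medium, followed by oxidation or acid-induced cyclisation at the freed carbinol, or the side-chain alkene may be damaged oxidatively. The fallback sets out from 20 and changes the protecting group before the oxidation. TBAF/AcOH in THF gives 2-[(1R)-1-hydroxy-4-methylpent-3-en-1-yl]-5,8-dimethoxy-1,4-naphthoquinone F3. Ac2O, pyridine and catalytic DMAP give (1R)-1-(5,8-dimethoxy-1,4-dioxo-1,4-dihydronaphthalen-2-yl)-4-methylpent-3-en-1-yl acetate F4. The same AgO/HNO3 then Na2S2O4 sequence, for which an acyloxy side chain is the established substrate type, gives (1R)-1-(5,8-dihydroxy-1,4-dioxo-1,4-dihydronaphthalen-2-yl)-4-methylpent-3-en-1-yl acetate F5. Brief saponification with 1 M NaOH under argon and acidification returns to 23; step 11 is bypassed.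

3. Step 6. The skipped alkene may migrate into conjugation with the ketone under the basic catalyst before reduction, or the enantioselectivity may be incomplete. The fallback sets out from 10 and forms the stereocentre by C–C bond formation instead of reduction. n-BuLi then DMF gives 3-(trimethylsilyl)prop-2-ynal F6. Asymmetric allylboration with (+)-B-allyldiisopinocampheylborane [(+)-Ipc2B(allyl), from (−)-α-pinene; Et2O, −78 °C, then NaOH/H2O2], which delivers allyl to the Re face, should give (3R)-1-(trimethylsilyl)hex-5-en-1-yn-3-ol F7. Cross-metathesis with excess 2-methyl-2-butene and second-generation Grubbs catalyst, RuCl2(=CHPh)(H2IMes)(PCy3), converts the vinyl group into the trisubstituted alkene and gives 13, where the route resumes.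

**Further compounds**
F1 | step 9 | chlorobis(triphenylphosphine)(3,6-dimethoxyphthaloyl)cobalt | COc1ccc(OC)c2c1C(=O)[Co-2](Cl)([P+](c3ccccc3)(c3ccccc3)c3ccccc3)([P+](c3ccccc3)(c3ccccc3)c3ccccc3)C2=O
F2 | step 9 | chloro(dimethylglyoxime)(pyridine)(3,6-dimethoxyphthaloyl)cobalt | COc1ccc(OC)c2c1C(=O)[Co-3]3(Cl)([n+]4ccccc4)([N+](O)=C(C)C(C)=[N+]3O)C2=O
F3 | step 10 | 2-[(1R)-1-hydroxy-4-methylpent-3-en-1-yl]-5,8-dimethoxy-1,4-naphthoquinone | CC(C)=CC[C@@H](O)C1=CC(=O)c2c(OC)ccc(OC)c2C1=O
F4 | step 10 | (1R)-1-(5,8-dimethoxy-1,4-dioxo-1,4-dihydronaphthalen-2-yl)-4-methylpent-3-en-1-yl acetate | CC(C)=CC[C@@H](OC(C)=O)C1=CC(=O)c2c(OC)ccc(OC)c2C1=O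
F5 | step 10 | (1R)-1-(5,8-dihydroxy-1,4-dioxo-1,4-dihydronaphthalen-2-yl)-4-methylpent-3-en-1-yl acetate | CC(C)=CC[C@@H](OC(C)=O)C1=CC(=O)c2c(O)ccc(O)c2C1=O
F6 | step 6 | 3-(trimethylsilyl)prop-2-ynal | O=CC#C[Si](C)(C)C
F7 | step 6 | (3R)-1-(trimethylsilyl)hex-5-en-1-yn-3-ol | C=CC[C@@H](O)C#C[Si](C)(C)C
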